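Time first: in theta, J (the tris adduct) reads 71 % at 1.33 min and 73 % at 15.0 min, a gap of 2 percentage points against a scatter of 2 points, so between those two readings theta shows no drift beyond the scatter.

| setting | epsilon | gamma | theta | north-east | south | east |
|---|---|---|---|---|---|---|
| L | 0.18 M | 0.18 M | 0.18 M | 0.18 M | 0.18 M | 0.18 M |
| D | 0.78 equiv | 1.9 equiv | 4.5 equiv | 0.800 equiv | 3.00 equiv | 4.00 equiv |
| remark | run made earlier | run made earlier | run made earlier |  |  |  |
| time |  |  |  | 15 min | 15 min | 15 min |

| run | time / min | J / % | Q / % |
|---|---|---|---|
| epsilon | 1.33 | 4 | 2 |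
| epsilon | 2.50 | 1 | 2 |
| epsilon | 4.00 | 3 | 4 |
| epsilon | 8.00 | 5 | 0 |
| epsilon | 15.0 | 4 | 4 |
| gamma | 1.33 | 32 | 2 |
| gamma | 4.00 | 35 | 0 |
| gamma | 8.00 | 32 | 0 |
| gamma | 10.0 | 35 | 2 |
| gamma | 15.0 | 37 | 0 |
| theta | 1.33 | 71 | 5 |
| theta | 2.50 | 76 | 0 |
| theta | 4.00 | 68 | 0 |
| theta | 8.00 | 69 | 0 |
| theta | 15.0 | 73 | 0 |

(readings scatter by 2 percentage points)

- a reading or a percentage of Q counts all its forms, free or not

* which of these holds the largest part of the L at the end of north-east (J / Z / L / Q)
* which of these holds the largest part of the L at the end of south (J / Z / L / Q)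
* which of these holds the largest part of the L at the end of east (J / Z / L / Q)
* how much J is there at the end of east, in percent of the L charged

Two chemists read these runs differently. The first says the L that is not J sits as Z, the mono adduct, and that J against Z follows the leftover D, so Z should lead in north-east.

The second follows one molecule of Z to its fork: it meets D and passes through Q to J, or it leaves for a product nobody reads. Her evidence is theta. There J averages 71.4 %, so with L taken as gone the balance leaves 2.07 D per L unused, yet J stays flat, and a waiting Z should keep turning into J.

Let y be J as a fraction of L charged, e the D charged per L, and m = e − 1 − y the mean spare D, midway between the spare D after the first addition and at the end. Her rule is y/(1 − y) = κm. Gamma, with mean J 34.2 %, gives 0.931, and theta gives 0.896. I take their mean, κ = 0.914, the odds of J against loss per equivalent of spare D, a selectivity factor.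

Solved for y, the rule gives J 56.7 % in south and 68.0 % in east. In north-east, D is the limiting reagent. Each L taken costs one D, Q two and J 3, so with epsilon's mean J 3.40 % and Q 2.40 %, L keeps 29.2 %, more than J or Q, and on her fork Z does not wait, so she names L among the four asked.

The forecast sides with the first chemist, giving Z, J, J and J 65 % in east, and saying “the balance must be mostly Z”, and my J for east stands above it.

Of the four asked, the flasks end with L, J and J in the lead; north-east holds L 31.0 % and Z 0 %, with 62.5 % as X, which stands outside the four, and east holds J 68.7 %.

    L + D → Z (k = 3.75 /M/s)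
    D + Z → Q (k = 0.845 /M/s)
    D + Q → J (k = 9.76 /M/s)
    E ⇌ Q, rate k4*(cs4 - [Q]) while solid is left; crystals form when [Q] > cs4 (solubility = 0.180 M, k = 1.22 /s)
    Z → X (k = 0.117 /s)
    D ⇌ G (K = 0.520, k = 0.217 /s)

In east at 0.00479 min, Z is made 3.97 times faster than it is used up, each step taken net, and that early moment is the first chemist's region, for at 7.50 min east holds Z 0 %. In a neighbour of east with 2.40 equiv of D, κ gives J 46.2 %, and that flask holds 45.9 %.

The readings were computed for an exercise; noise was put on by code.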